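**Remark on the chemistry:** all locants (C1–C15) are those of the germacrane skeleton of the target and are used for every intermediate: ring C1–C10, C11 on C7, C12 the lactone carbonyl, C13 the hydroxymethyl carbon, C14 the methyl on C10, C15 the methyl on C4. C2 of 27 and the lactol carbon of 35 are expected as epimer mixtures, which has no consequence.

## Analysis of the target

Glaucolide L (38) is a germacranolide: a ten-membered carbocycle (C1–C10) fused through C6–C7 to a butenolide (O–C6, C7=C11, C12=O) whose C11 carries a free hydroxymethyl group (C13). It has six stereocentres: C1 (S, acetate), C4 and C5 (R,R, a trans epoxide, C4 quaternary with C15), C6 (S, lactone oxygen), C8 (S, methacrylate) and C10 (S, methyl). The C1 acetate is trans to the C10 methyl across the ring, C4–C5–C6 are contiguous, and the C6 and C8 oxygens are 1,3-syn across the sp2 carbon C7. The C10/C1 pair is separated from the C4–C8 block by methylene groups, so neither block can relay stereochemical information to the other. The sensitive groups are the trisubstituted epoxide next to the lactone oxygen, the methacrylate (a polymerisable Michael acceptor), two different esters beside a free primary alcohol that sits cis-1,4 to the C8 ester (acyl migration), and the γ-hydrogen of the butenolide at C6. The synthesis is hard for two reasons: a ten-membered ring has to be closed, and the tetrasubstituted C7=C11 alkene carries four different oxygenated carbons, of which C12 and C13 differ only in oxidation level and in their position relative to C6. The strategy rests on one feature: C2 lies between C1, whose oxygen can be a ketone, and C3, which is allylic to the C4=C5 alkene that precedes the epoxide. The C2–C3 bond is therefore the bond between the α-carbon of a C1 β-keto ester and the terminus of a C3–C5 allyl unit, and neither atom is a stereocentre.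

## Retrosynthetic reasoning

38 ⇒ 37. The two C–O bonds of the epoxide are cut first. The epoxide is the most fragile group, and an E-configured C4=C5 alkene in the ten-membered ring exposes only its outer face, which is the face required. The forward step has to epoxidise C4=C5 while leaving the butenolide and methacrylate alkenes alone; their electron poverty secures this.

37 ⇒ 36 ⇒ 34. The lactone C12–O bond is cut, and C12 is taken back to the alcohol level, giving triol 34 with two equivalent hydroxymethyl arms on C11. Only the arm cis to the C6 hydroxyl can close a five-membered lactol, but an oxidant cannot tell the arms apart. The forward plan therefore oxidises both (36) and returns the non-lactonised arm to the alcohol (37). What is gained is a C7=C11 alkene with no geometry to control in all earlier intermediates.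

34 ⇒ 28. The C8–O and C1–O acyl bonds and the protecting groups are removed, and the C1 carbinol is traced to ketone 28. The ketone is needed because C1 is the activating carbonyl of the ring-closing nucleophile. The forward sequence must set C1 on the ring and acylate C8 before the C13 hydroxyl is uncovered.

28 ⇒ 27 ⇒ 26. After adding a methoxycarbonyl group at C2, the C2–C3 bond is cut. This is the only ring bond whose two ends are a stabilised carbanion and an allyl terminus without a stereocentre. Cutting here keeps C6, C8 and C10 in an open chain where they can be set one at a time, and the allylic carbonate 26 already holds the E alkene. The forward reaction has to close the ten-membered ring at C3 and not the eight-membered ring at C5, and keep the E geometry.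

26 ⇒ 24. The C1–C2 bond is cut to aldehyde 24 and a two-carbon ester enolate. The β-keto ester is made last in the open chain because it would not survive the organolithium chemistry that builds C6–C8.

24 ⇒ 21 ⇒ 20 ⇒ 11 + 17. The C6–C7 bond is cut between a C7 alkenyl anion (from vinyl bromide 11) and enal 17, which brings C3–C6 with the E alkene and the carbonate already in place. C6 is set afterwards by reagent-controlled reduction of dienone 20, because 1,3-induction from C8 across an sp2 carbon cannot be relied on.

11 ⇒ 10 ⇒ 9 ⇒ 6 + 2. The C8–C9 bond is cut between bromo enal 6 and the organomagnesium derivative of bromide 2, which carries C10 from the chiral pool. C8 is set by reduction of bromo enone 9, where the bromoalkenyl and CH2 groups differ strongly in size.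

6 ⇒ 4 ⇒ 3; 17 ⇒ 12; 2 ⇒ 1. The C7=C11 bond comes from dibromo-olefination of the symmetrical ketone 3, and the two bromines of 4 are replaced in turn by C8 and C6. Enal 17 comes from 12 by allylic oxidation, which fixes the E geometry, and 2 is the silyl ether of 1.

## Alternatives that were turned down

Alternative 1: The C7–C8 and C11–C13 bonds are cut in a saturated γ-lactone. In the forward step a sulfur-stabilised C8 acyl-anion equivalent adds in conjugate fashion to C7 of a C6-substituted unsaturated lactone, and the lactone enolate is hydroxymethylated at C11, giving A1 in one operation.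
- For it: three components are joined at once, the trans,trans arrangement follows from the single C6 stereocentre, C12 and C13 are different from the start, and C1 is set in the open chain. On the last two points it is stronger than the chosen route, which needs steps 29–30 and a reduction on the macrocycle (step 23).
- Against it: in the target C7 and C11 are sp2, so both stereocentres made in the key step are destroyed again by a late dehydrogenation of a fully substituted lactone. C8 arrives at the ketone level and must be reduced with control next to a crowded centre. A1 contains neither C4 nor the ring, so the ten-membered ring and the trisubstituted E alkene are still to be made, with poor geometric control if closed by metathesis.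
- Comparison: the chosen strategy offers the ring and the alkene geometry in one step that creates no stereocentre.

Alternative 2: The epoxide C4–O bond and the lactone C12–O bond are traced to a macrocyclic cis-5,6-epoxide with a free tertiary C4 hydroxyl and a C12 ester. In the forward step base moves the epoxide (Payne rearrangement, inversion at C5) and the released C6 alkoxide lactonises, giving A2.
- For it: the epoxide configuration follows from a stereospecific intramolecular displacement and not from a facial preference of the macrocycle, which is stronger than step 31 of the chosen route. The C4 centre comes from the terpene pool, lactonisation pulls the epoxide equilibrium, and C12 and C13 are differentiated.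
- Against it: the cascade presupposes the ten-membered ring, so the ring closure is not solved but moved to a substrate that already carries a cis epoxide, a tertiary alcohol and a geometrically defined tetrasubstituted ester. The backside attack of O4 on C5 needs an anti-periplanar alignment inside the ring that leads to a trans-fused epoxide and may not be reachable. C1, C8 and C10 must still be introduced far from the pool stereocentre.
- Comparison: the chosen strategy closes the ring directly and pays with a less certain epoxidation.

Alternative 3: The C5–C6 bond is cut. In the forward step a Lewis acid activates a C5 aldehyde and the γ-carbon (C6) of a silyloxyfuran attacks it (intramolecular vinylogous Mukaiyama aldol), closing the ten-membered ring, forming the butenolide and creating C5 and C6, to give A3.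
- For it: it is the most convergent plan. Ring and lactone form together with the esters already in place, C12 and C13 are different from the start, and only epoxide closure remains. On step economy it is clearly stronger than the chosen route.
- Against it: two stereocentres are formed during a medium-ring closure with no dependable control element. The aldehyde sits on a fully substituted, silyloxy-bearing C4, and the Lewis acid meets a methacrylate, an acetate and silyl ethers. C5 must come out with the one configuration that lets O4 displace it with inversion.
- Comparison: the key step of the chosen strategy forms no stereocentre, so its open questions are only regiochemistry and ring closure against oligomerisation.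

Key step: step 21

## Steps

Step 1
Reactants: 1 (R)-3-bromo-2-methylpropan-1-ol
Product: 2 (R)-(3-bromo-2-methylpropoxy)(tert-butyl)dimethylsilane
Conditions: TBSCl, imidazole, DMF, rt
Reagents that add atoms: tert-butyldimethylsilyl chloride, CC(C)(C)[Si](C)(C)Cl
Why: Standard imidazole-promoted silylation of a primary alcohol; the stereocentre (future C10) is not involved.

Step 2
Reactants: 3 2,2-dimethyl-1,3-dioxan-5-one
Product: 4 5-(dibromomethylene)-2,2-dimethyl-1,3-dioxane
Conditions: CBr4, PPh3, CH2Cl2, 0 °C → rt
Reagents that add atoms: carbon tetrabromide, BrC(Br)(Br)Br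
Why: Ramirez dibromo-olefination of an electron-poor α,α'-dialkoxy ketone; the two ring CH2O arms are equivalent, so the future tetrasubstituted C7=C11 alkene has no geometry to control.

Step 3
Reactants: 4 5-(dibromomethylene)-2,2-dimethyl-1,3-dioxane
Product: 6 2-bromo-2-(2,2-dimethyl-1,3-dioxan-5-ylidene)acetaldehyde, via lithium bromocarbenoid 5 (not isolated)
Conditions: n-BuLi (1.05 equiv), THF/Et2O, −105 °C; then DMF, −105 → −78 °C; aq. NH4Cl
Reagents that add atoms: N,N-dimethylformamide, CN(C)C=O
Why: Bromine–lithium exchange at very low temperature gives the 1-bromo-1-lithioalkene, which cannot undergo a Fritsch–Buttenberg–Wiechell shift without forming a strained cycloalkyne and is held by the neighbouring acetal oxygen. Formylation with DMF is the usual trapping of such carbenoids.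

Step 4
Reactants: 2 (R)-(3-bromo-2-methylpropoxy)(tert-butyl)dimethylsilane; 6 2-bromo-2-(2,2-dimethyl-1,3-dioxan-5-ylidene)acetaldehyde
Product: 8 (4S)-1-bromo-5-((tert-butyldimethylsilyl)oxy)-1-(2,2-dimethyl-1,3-dioxan-5-ylidene)-4-methylpentan-2-ol (both epimers at the carbinol carbon C8), via alkylmagnesium bromide 7 (not isolated)
Conditions: Mg, THF, 40 °C; then 6, THF, −78 → 0 °C
Reagents that add atoms: none
Why: Grignard formation from the primary bromide and 1,2-addition to an enal whose β-carbon is fully substituted form the C8–C9 bond. C8 is formed without control and is corrected in steps 5 and 6.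

Step 5
Reactants: 8 bromo allylic alcohol (C8 epimers)
Product: 9 (S)-1-bromo-5-((tert-butyldimethylsilyl)oxy)-1-(2,2-dimethyl-1,3-dioxan-5-ylidene)-4-methylpentan-2-one
Conditions: Dess–Martin periodinane, NaHCO3, CH2Cl2, rt
Reagents that add atoms: none
Why: Dess–Martin oxidation of a secondary allylic alcohol under buffered conditions; the silyl ether, acetonide and vinylic bromide are inert.

Step 6
Reactants: 9 α-bromo enone
Product: 10 (2S,4S)-1-bromo-5-((tert-butyldimethylsilyl)oxy)-1-(2,2-dimethyl-1,3-dioxan-5-ylidene)-4-methylpentan-2-ol (8S,10S in skeleton numbering)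
Conditions: (R)-Me-CBS oxazaborolidine, BH3·SMe2, THF, −30 °C; MeOH
Reagents that add atoms: none
Why: Corey–Bakshi–Shibata reduction in which the α-bromoalkenyl group is the large and the CH2 group the small substituent, so the (R)-catalyst should deliver hydride to give the 8S carbinol. This is catalyst control, and the remote C10 centre should have little influence.

Step 7
Reactants: 10 (8S,10S)-bromo allylic alcohol
Product: 11 (8S,10S)-C7 vinylic bromide with C8 4-methoxybenzyl ether and C1 TBS ether: tert-butyl{[(2S,4S)-5-bromo-5-(2,2-dimethyl-1,3-dioxan-5-ylidene)-4-((4-methoxybenzyl)oxy)-2-methylpentyl]oxy}dimethylsilane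
Conditions: NaH, PMBCl, Bu4NI (cat.), THF/DMF, 0 °C → rt
Reagents that add atoms: 4-methoxybenzyl chloride, COc1ccc(CCl)cc1
Why: Williamson etherification of the secondary alkoxide, which cannot displace the vinylic bromide. The PMB ether withstands t-BuLi at −78 °C and is later removed oxidatively.

Step 8
Reactants: 12 3-methylbut-2-en-1-ol (prenol)
Product: 13 tert-butyldimethyl((3-methylbut-2-en-1-yl)oxy)silane
Conditions: TBSCl, imidazole, CH2Cl2, rt
Reagents that add atoms: tert-butyldimethylsilyl chloride, CC(C)(C)[Si](C)(C)Cl
Why: Standard silylation; the silyl ether marks the future C6 end so that the two allylic oxygens stay distinguishable.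

Step 9
Reactants: 13 prenyl TBS ether
Product: 14 (E)-4-((tert-butyldimethylsilyl)oxy)-2-methylbut-2-en-1-ol
Conditions: SeO2 (cat.), t-BuOOH, salicylic acid (cat.), CH2Cl2, rt
Reagents that add atoms: tert-butyl hydroperoxide, CC(C)(C)OO; selenium dioxide (oxygen-transfer catalyst), O=[Se]=O
Why: Riley allylic oxidation (ene reaction then [2,3]-shift) attacks the E-methyl group of the trisubstituted alkene and gives the (E)-allylic alcohol, which fixes the later C4=C5 geometry. A minor over-oxidised enal is separated.

Step 10
Reactants: 14 (E)-allylic alcohol
Product: 15 (E)-4-((tert-butyldimethylsilyl)oxy)-2-methylbut-2-en-1-yl methyl carbonate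
Conditions: ClCO2Me, pyridine, CH2Cl2, 0 °C
Reagents that add atoms: methyl chloroformate, COC(=O)Cl
Why: Acylation with the chloroformate installs at C3 the leaving group of the key step. Carrying it from here avoids a protecting-group exchange on the advanced chain.

Step 11
Reactants: 15 silyl ether carbonate
Product: 16 (E)-4-hydroxy-2-methylbut-2-en-1-yl methyl carbonate
Conditions: HF·pyridine, THF, 0 °C
Reagents that add atoms: none
Why: Acidic fluoride removes the primary silyl ether without touching the carbonate. The two oxygens are trans across the alkene, so the carbonate cannot migrate.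

Step 12
Reactants: 16 hydroxy carbonate
Product: 17 (E)-methyl (2-methyl-4-oxobut-2-en-1-yl) carbonate
Conditions: MnO2, CH2Cl2, rt
Reagents that add atoms: none
Why: MnO2 oxidises the allylic alcohol selectively to the enal under neutral conditions and should not isomerise the E alkene.

Step 13
Reactants: 11 (8S,10S)-vinylic bromide; 17 (E)-enal carbonate
Product: 19 open-chain bis-allylic alcohol (both C6 epimers; 8S,10S): C3 methyl carbonate, E-C4=C5, C6 hydroxyl, C7 (2,2-dimethyl-1,3-dioxan-5-ylidene), C8 PMB ether, C1 TBS ether, via alkenyllithium 18 (not isolated)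
Conditions: t-BuLi (2.1 equiv), Et2O, −78 °C; then 17 (1.3 equiv), −78 °C
Reagents that add atoms: none
Why: Bromine–lithium exchange gives a 2-lithio allylic ether that is stable at −78 °C and adds 1,2 to the aldehyde far faster than to the carbonate, forming the C6–C7 bond. C6 is formed as a mixture and is corrected in steps 14 and 15.

Step 14
Reactants: 19 bis-allylic alcohol (C6 epimers)
Product: 20 (8S,10S)-cross-conjugated C6 dienone
Conditions: Dess–Martin periodinane, NaHCO3, CH2Cl2, 0 °C → rt
Reagents that add atoms: none
Why: Dess–Martin oxidation of the bis-allylic alcohol under buffered, non-basic conditions that leave the allylic carbonate and the PMB ether alone.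

Step 15
Reactants: 20 C6 dienone
Product: 21 (6R,8S,10S)-C6 alcohol
Conditions: (S)-Me-CBS oxazaborolidine, catecholborane, toluene, −78 °C
Reagents that add atoms: none
Why: Corey–Bakshi–Shibata reduction with catecholborane is 1,2-selective for enones. The fully substituted, α-branched C7 alkenyl group is the large substituent and the α-unsubstituted C5 alkenyl group the small one, so the (S)-catalyst should give 6R, which is the 6,8-syn isomer.

Step 16
Reactants: 21 (6R,8S,10S)-C6 alcohol
Product: 22 (6R,8S,10S)-C6 TBS ether (C1 TBS ether, C8 PMB ether, C3 methyl carbonate)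
Conditions: TBSOTf, 2,6-lutidine, CH2Cl2, −78 °C
Reagents that add atoms: tert-butyldimethylsilyl triflate, CC(C)(C)[Si](C)(C)OS(=O)(=O)C(F)(F)F
Why: The silyl triflate is needed for the hindered bis-allylic alcohol; at −78 °C with a hindered base the acetonide and the carbonate are not attacked.

Step 17
Reactants: 22 bis-TBS ether
Product: 23 (6R,8S,10S)-C1 primary alcohol
Conditions: HF·pyridine, pyridine, THF, 0 °C
Reagents that add atoms: none
Why: Buffered HF·pyridine cleaves a primary TBS ether much faster than the hindered secondary bis-allylic one and leaves the acetonide intact.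

Step 18
Reactants: 23 C1 alcohol
Product: 24 (6R,8S,10S)-C1 aldehyde
Conditions: Dess–Martin periodinane, NaHCO3, CH2Cl2, rt
Reagents that add atoms: none
Why: Dess–Martin oxidation under buffered conditions gives the α-branched aldehyde without epimerising C10.

Step 19
Reactants: 24 C1 aldehyde
Product: 25 β-hydroxy methyl ester (both C1 epimers; 6R,8S,10S)
Conditions: LiN(i-Pr)2, MeOAc, THF, −78 °C; then 24, −78 °C
Reagents that add atoms: methyl acetate, CC(=O)OC
Why: Aldol addition of the lithium enolate of methyl acetate to the aldehyde at −78 °C is faster than attack on the carbonate or enolisation toward C10. The new carbinol centre is removed by the next oxidation.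

Step 20
Reactants: 25 β-hydroxy ester
Product: 26 (6R,8S,10S)-β-keto methyl ester with C3 allylic methyl carbonate (cyclisation precursor)
Conditions: Dess–Martin periodinane, NaHCO3, CH2Cl2, rt
Reagents that add atoms: none
Why: Dess–Martin oxidation of a β-hydroxy ester to the β-keto ester is standard and neutral, so C10, now α to a ketone, is not epimerised.

Step 21
Reactants: 26 open-chain β-keto ester allylic carbonate
Product: 27 ten-membered β-keto ester (6R,8S,10S; E-C4=C5; C2 epimers): methyl ester at C2, ketone at C1, C6 TBS ether, C7 (2,2-dimethyl-1,3-dioxan-5-ylidene), C8 PMB ether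
Conditions: Pd(PPh3)4 (10 mol %), THF, 65 °C, slow addition of 26 to 0.002 M
Reagents that add atoms: none
Why: Zerovalent palladium ionises the primary allylic carbonate of 26 (oxidative addition with loss of CO2) to a cationic divalent palladium η3-allyl complex spanning C3–C4–C5, and the methoxide set free deprotonates only the doubly activated C2–H (pKa about 11), so no external base is present and C10 is not epimerised. The soft enolate attacks the allyl ligand from the face opposite to the metal; the closest known reaction type is the palladium-catalysed intramolecular allylic alkylation of β-keto esters with allylic carbonates (Tsuji–Trost reaction under neutral conditions), which is known to close medium and large carbocycles. The ten-membered ring is closed by attack at the distal, unsubstituted terminus C3, so that all three allyl carbons become ring members (endo mode), in competition with exo attack at C5, which would give an eight-membered ring carrying an isopropenyl group. C3 should be preferred because it is a bare CH2, whereas C5 is flanked by the C6 silyl ether and the fully substituted C7 alkylidene. The E geometry of C4=C5 is carried over because the E carbonate gives the syn allyl complex and syn–anti exchange would need a σ-complex at the hindered C5. O-allylation of the enolate is reversible under the reaction conditions and drains into the C-alkylated ketone, and cyclisation is favoured over oligomerisation by slow addition at high dilution and by the A1,3 strain around the C7 alkylidene, which limits the rotamers of the chain. No lasting stereocentre is formed: C2 is obtained as a mixture of epimers that disappears in step 22.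

Step 22
Reactants: 27 ten-membered β-keto ester
Product: 28 (6R,8S,10S)-ten-membered C1 ketone (E-C4=C5, C6 TBS ether, C8 PMB ether, C7 dioxanylidene)
Conditions: LiCl, H2O, DMSO, 130 °C
Reagents that add atoms: none
Why: Krapcho dealkoxycarbonylation (chloride attack at the ester methyl, then decarboxylation) runs near neutrality; both C2 epimers converge and the enolate is protonated at C2, so C10 should be preserved.

Step 23
Reactants: 28 C1 ketone
Product: 29 (1S,6R,8S,10S)-C1 alcohol
Conditions: (R)-Me-CBS oxazaborolidine (1 equiv), BH3·SMe2, THF, −30 °C; MeOH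
Reagents that add atoms: none
Why: Corey–Bakshi–Shibata reduction in which the branched C10 side is the large and the C2 methylene the small substituent, so the (R)-catalyst should give the 1S alcohol, trans to the C10 methyl on the ring. Catalysed reduction of the ketone is faster than hydroboration of the hindered alkenes.

Step 24
Reactants: 29 C1 alcohol
Product: 30 (1S,6R,8S,10S)-C1 acetate
Conditions: Ac2O, pyridine, DMAP (cat.), CH2Cl2, rt
Reagents that add atoms: acetic anhydride, CC(=O)OC(C)=O
Why: DMAP-catalysed acetylation of the only free hydroxyl group.

Step 25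
Reactants: 30 C1 acetate with C8 PMB ether
Product: 31 (1S,6R,8S,10S)-C8 alcohol
Conditions: DDQ, CH2Cl2/pH 7 buffer, 0 °C
Reagents that add atoms: none
Why: Oxidative cleavage of the PMB ether by DDQ (benzylic hydride abstraction, hydrolysis of the oxocarbenium ion) is much faster at 0 °C than oxidation of the allylic silyl ether, and the buffer protects the acetonide.

Step 26
Reactants: 31 C8 alcohol
Product: 32 (1S,6R,8S,10S)-C8 methacrylate (C1 acetate, C6 TBS ether, C12/C13 acetonide)
Conditions: methacrylic anhydride, Et3N, DMAP, CH2Cl2, rt
Reagents that add atoms: methacrylic anhydride, C=C(C)C(=O)OC(=O)C(C)=C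
Why: DMAP-catalysed acyl transfer to the only free hydroxyl group. The ester is installed while C13 is still masked, so no primary alcohol competes.

Step 27
Reactants: 32 C8 methacrylate
Product: 33 (1S,6R,8S,10S)-C6 alcohol (acetonide retained)
Conditions: HF·pyridine, THF, 0 °C → rt
Reagents that add atoms: none
Why: Acidic fluoride removes the hindered secondary silyl ether without generating an alkoxide that could move an acyl group. Partial loss of the acetonide would be harmless because step 28 removes it.

Step 28
Reactants: 33 C6 alcohol acetonide
Product: 34 (1S,6R,8S,10S)-6,12,13-triol (C1 acetate, C8 methacrylate)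
Conditions: PPTS, MeOH, rt
Reagents that add atoms: none
Why: Mild acid-catalysed transacetalisation to methanol frees the two equivalent hydroxymethyl arms. The conditions are too mild to ionise the bis-allylic C6 alcohol or to transesterify the esters.

Step 29
Reactants: 34 triol
Product: 36 (1S,6R,8S,10S)-13-oxo-6,12-lactone (formyl butenolide; C1 acetate, C8 methacrylate, E-C4=C5), via lactol 35 (not isolated)
Conditions: TEMPO (2,2,6,6-tetramethylpiperidin-1-oxyl, 0.2 equiv), PhI(OAc)2 (4.5 equiv), CH2Cl2, rt
Reagents that add atoms: none
Why: Oxoammonium oxidation (TEMPO/PhI(OAc)2 oxidative lactonisation of a 2-ene-1,4-diol) is selective for primary over secondary alcohols; the C12 aldehyde is captured by the cis C6 hydroxyl as lactol 35 and oxidised on to the lactone. The other arm cannot lactolise and is taken to the aldehyde, so both orders of attack on the two equivalent arms should converge on 36. Material that stops at the C13 alcohol stage is already the product of step 30.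

Step 30
Reactants: 36 13-oxo lactone
Product: 37 (1S,6R,8S,10S)-13-hydroxy-6,12-lactone (4,5-deoxy precursor of the target)
Conditions: NaBH4, CeCl3·7H2O, MeOH, −78 °C
Reagents that add atoms: none
Why: Luche reduction is 1,2-selective and at −78 °C reduces only the aldehyde. The lactone, the acetate, the methacrylate and the fully substituted β-carbon C7 should not react.

Step 31
Reactants: 37 13-hydroxy lactone
Product: 38 glaucolide L (1S,4R,5R,6S,8S,10S)
Conditions: mCPBA, NaHCO3, CH2Cl2, 0 °C
Reagents that add atoms: 3-chloroperbenzoic acid, OOC(=O)c1cccc(Cl)c1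
Why: Prilezhaev epoxidation; C4=C5 is the only electron-rich alkene, the butenolide and methacrylate alkenes being deactivated by conjugation. In the conformer that places C6–H in the alkene plane (A1,3 strain with C15) the ring chain covers one face, so the peracid should attack the outer face, which corresponds to 4R,5R; syn addition to the E alkene gives the trans epoxide.

## Compound list

1 | (R)-3-bromo-2-methylpropan-1-ol | OC[C@@H](C)CBr | starting material
2 | (R)-(3-bromo-2-methylpropoxy)(tert-butyl)dimethylsilane | CC(C)(C)[Si](C)(C)OC[C@@H](C)CBr | intermediate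
3 | 2,2-dimethyl-1,3-dioxan-5-one | CC1(C)OCC(=O)CO1 | starting material
4 | 5-(dibromomethylene)-2,2-dimethyl-1,3-dioxane | CC1(C)OCC(=C(Br)Br)CO1 | intermediate
5 | [bromo(2,2-dimethyl-1,3-dioxan-5-ylidene)methyl]lithium (not isolated) | [Li]C(Br)=C1COC(C)(C)OC1 | intermediate
6 | 2-bromo-2-(2,2-dimethyl-1,3-dioxan-5-ylidene)acetaldehyde | O=CC(Br)=C1COC(C)(C)OC1 | intermediate
7 | (R)-[3-((tert-butyldimethylsilyl)oxy)-2-methylpropyl]magnesium bromide (not isolated) | CC(C)(C)[Si](C)(C)OC[C@@H](C)C[Mg]Br | intermediate
8 | (4S)-1-bromo-5-((tert-butyldimethylsilyl)oxy)-1-(2,2-dimethyl-1,3-dioxan-5-ylidene)-4-methylpentan-2-ol, both C2 (skeleton C8) epimers | CC(C)(C)[Si](C)(C)OC[C@@H](C)CC(O)C(Br)=C1COC(C)(C)OC1 | intermediate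
9 | (S)-1-bromo-5-((tert-butyldimethylsilyl)oxy)-1-(2,2-dimethyl-1,3-dioxan-5-ylidene)-4-methylpentan-2-one | CC(C)(C)[Si](C)(C)OC[C@@H](C)CC(=O)C(Br)=C1COC(C)(C)OC1 | intermediate
10 | (2S,4S)-1-bromo-5-((tert-butyldimethylsilyl)oxy)-1-(2,2-dimethyl-1,3-dioxan-5-ylidene)-4-methylpentan-2-ol | CC(C)(C)[Si](C)(C)OC[C@@H](C)C[C@H](O)C(Br)=C1COC(C)(C)OC1 | intermediate
11 | tert-butyl{[(2S,4S)-5-bromo-5-(2,2-dimethyl-1,3-dioxan-5-ylidene)-4-((4-methoxybenzyl)oxy)-2-methylpentyl]oxy}dimethylsilane | CC(C)(C)[Si](C)(C)OC[C@@H](C)C[C@H](OCc1ccc(OC)cc1)C(Br)=C1COC(C)(C)OC1 | intermediate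
12 | 3-methylbut-2-en-1-ol (prenol) | CC(C)=CCO | starting material
13 | tert-butyldimethyl((3-methylbut-2-en-1-yl)oxy)silane | CC(C)=CCO[Si](C)(C)C(C)(C)C | intermediate
14 | (E)-4-((tert-butyldimethylsilyl)oxy)-2-methylbut-2-en-1-ol | OC/C(C)=C/CO[Si](C)(C)C(C)(C)C | intermediate
15 | (E)-4-((tert-butyldimethylsilyl)oxy)-2-methylbut-2-en-1-yl methyl carbonate | COC(=O)OC/C(C)=C/CO[Si](C)(C)C(C)(C)C | intermediate
16 | (E)-4-hydroxy-2-methylbut-2-en-1-yl methyl carbonate | COC(=O)OC/C(C)=C/CO | intermediate
17 | (E)-methyl (2-methyl-4-oxobut-2-en-1-yl) carbonate | COC(=O)OC/C(C)=C/C=O | intermediate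
18 | C7 alkenyllithium derived from 11 (8S,10S; not isolated) | [Li]C(=C1COC(C)(C)OC1)[C@@H](OCc1ccc(OC)cc1)C[C@H](C)CO[Si](C)(C)C(C)(C)C | intermediate
19 | open-chain bis-allylic alcohol, both C6 epimers, (8S,10S): C3 methyl carbonate, E-C4=C5, C7 dioxanylidene, C8 PMB ether, C1 TBS ether | COC(=O)OC/C(C)=C/C(O)C(=C1COC(C)(C)OC1)[C@@H](OCc1ccc(OC)cc1)C[C@H](C)CO[Si](C)(C)C(C)(C)C | intermediate
20 | (8S,10S)-C6 dienone of the same chain | COC(=O)OC/C(C)=C/C(=O)C(=C1COC(C)(C)OC1)[C@@H](OCc1ccc(OC)cc1)C[C@H](C)CO[Si](C)(C)C(C)(C)C | intermediate
21 | (6R,8S,10S)-C6 alcohol | COC(=O)OC/C(C)=C/[C@@H](O)C(=C1COC(C)(C)OC1)[C@@H](OCc1ccc(OC)cc1)C[C@H](C)CO[Si](C)(C)C(C)(C)C | intermediate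
22 | (6R,8S,10S)-C6 TBS ether, C1 TBS ether | COC(=O)OC/C(C)=C/[C@@H](O[Si](C)(C)C(C)(C)C)C(=C1COC(C)(C)OC1)[C@@H](OCc1ccc(OC)cc1)C[C@H](C)CO[Si](C)(C)C(C)(C)C | intermediate
23 | (6R,8S,10S)-C1 primary alcohol | COC(=O)OC/C(C)=C/[C@@H](O[Si](C)(C)C(C)(C)C)C(=C1COC(C)(C)OC1)[C@@H](OCc1ccc(OC)cc1)C[C@H](C)CO | intermediate
24 | (6R,8S,10S)-C1 aldehyde | COC(=O)OC/C(C)=C/[C@@H](O[Si](C)(C)C(C)(C)C)C(=C1COC(C)(C)OC1)[C@@H](OCc1ccc(OC)cc1)C[C@H](C)C=O | intermediate
25 | (6R,8S,10S)-β-hydroxy methyl ester, both C1 epimers | COC(=O)OC/C(C)=C/[C@@H](O[Si](C)(C)C(C)(C)C)C(=C1COC(C)(C)OC1)[C@@H](OCc1ccc(OC)cc1)C[C@H](C)C(O)CC(=O)OC | intermediate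
26 | (6R,8S,10S)-open-chain β-keto methyl ester with C3 allylic methyl carbonate | COC(=O)OC/C(C)=C/[C@@H](O[Si](C)(C)C(C)(C)C)C(=C1COC(C)(C)OC1)[C@@H](OCc1ccc(OC)cc1)C[C@H](C)C(=O)CC(=O)OC | intermediate
27 | (6R,8S,10S)-ten-membered β-keto ester, E-C4=C5, C2 epimers | COC(=O)C1C/C(C)=C/[C@@H](O[Si](C)(C)C(C)(C)C)C(=C2COC(C)(C)OC2)[C@@H](OCc2ccc(OC)cc2)C[C@H](C)C1=O | intermediate
28 | (6R,8S,10S)-ten-membered C1 ketone | C1C/C(C)=C/[C@@H](O[Si](C)(C)C(C)(C)C)C(=C2COC(C)(C)OC2)[C@@H](OCc2ccc(OC)cc2)C[C@H](C)C1=O | intermediate
29 | (1S,6R,8S,10S)-C1 alcohol | COc1ccc(CO[C@H]2C[C@H](C)[C@@H](O)CC/C(C)=C/[C@@H](O[Si](C)(C)C(C)(C)C)C2=C2COC(C)(C)OC2)cc1 | intermediate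
30 | (1S,6R,8S,10S)-C1 acetate | COc1ccc(CO[C@H]2C[C@H](C)[C@@H](OC(C)=O)CC/C(C)=C/[C@@H](O[Si](C)(C)C(C)(C)C)C2=C2COC(C)(C)OC2)cc1 | intermediate
31 | (1S,6R,8S,10S)-C8 alcohol | O[C@H]1C[C@H](C)[C@@H](OC(C)=O)CC/C(C)=C/[C@@H](O[Si](C)(C)C(C)(C)C)C1=C1COC(C)(C)OC1 | intermediate
32 | (1S,6R,8S,10S)-C8 methacrylate | C=C(C)C(=O)O[C@H]1C[C@H](C)[C@@H](OC(C)=O)CC/C(C)=C/[C@@H](O[Si](C)(C)C(C)(C)C)C1=C1COC(C)(C)OC1 | intermediate
33 | (1S,6R,8S,10S)-C6 alcohol, acetonide retained | C=C(C)C(=O)O[C@H]1C[C@H](C)[C@@H](OC(C)=O)CC/C(C)=C/[C@@H](O)C1=C1COC(C)(C)OC1 | intermediate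
34 | (1S,6R,8S,10S)-6,12,13-triol | C=C(C)C(=O)O[C@H]1C[C@H](C)[C@@H](OC(C)=O)CC/C(C)=C/[C@@H](O)C1=C(CO)CO | intermediate
35 | 6,12-lactol with free C13 hydroxyl (lactol epimers; not isolated) | C=C(C)C(=O)O[C@H]1C[C@H](C)[C@@H](OC(C)=O)CC/C(C)=C/[C@H]2OC(O)C(CO)=C12 | intermediate
36 | (1S,6R,8S,10S)-13-oxo-6,12-lactone | C=C(C)C(=O)O[C@H]1C[C@H](C)[C@@H](OC(C)=O)CC/C(C)=C/[C@H]2OC(=O)C(C=O)=C12 | intermediate
37 | (1S,6R,8S,10S)-13-hydroxy-6,12-lactone with E-C4=C5 | C=C(C)C(=O)O[C@H]1C[C@H](C)[C@@H](OC(C)=O)CC/C(C)=C/[C@H]2OC(=O)C(CO)=C12 | intermediate
38 | glaucolide L | C=C(C)C(=O)O[C@H]1C[C@H](C)[C@@H](OC(C)=O)CC[C@@]2(C)O[C@@H]2[C@H]2OC(=O)C(CO)=C12 | target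

## Step count and least certain steps

Total step count: 31. Longest linear sequence: 25 steps (from 3: steps 2–7 and 13–31).

Step 21 (key step). The likely failures are oligomerisation in place of ring closure, attack at C5 to give the eight-membered ring, and β-hydride loss from the allyl complex to a 1,3-diene, because closure of a ten-membered ring is slow and leaves the allyl complex time for other paths. The fallback forms the same bond without palladium. It sets out from 26: methanolysis of the carbonate (K2CO3, MeOH) gives allylic alcohol F1, an Appel reaction (CBr4, PPh3) gives allylic bromide F2, and Cs2CO3 in MeCN at high dilution alkylates the β-keto ester directly at the primary allylic carbon. The route is rejoined at 27.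

Step 15. The catalyst may discriminate poorly between the two alkenyl groups of the dienone, and 1,4-reduction may compete, because both flanking groups are unsaturated. The fallback makes the C6–C7 bond and the C6 centre together. It sets out from 11: bromine–lithium exchange and transmetalation with ZnBr2 give alkenylzinc bromide F3, which is added to 17 in the presence of a chiral amino alcohol ligand (3-exo-morpholinoisoborneol) and a diamine that sequesters the lithium halide. The route is rejoined at 21, and steps 13–15 are bypassed.

Step 23. The conformation of the ten-membered ring may impose its own facial preference on the C1 carbonyl and override the catalyst, giving the C1 epimer. The fallback uses inversion. It sets out from 28: reduction with a bulky hydride (LiBH(s-Bu)3) or the enantiomeric catalyst, whichever is the matched case, gives the (1R)-alcohol F4, and a Mitsunobu reaction with acetic acid (PPh3, diisopropyl azodicarboxylate) delivers the acetate with inversion. The route is rejoined at 30.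

Step 29. Molecules that are oxidised first at the arm that cannot lactolise keep a free bis-allylic C6 hydroxyl for longer, which may be oxidised to the dienone. The formyl butenolide may also enolise at C6, and the C8 ester may migrate to the C13 oxygen. The fallback oxidises both arms before C6 is unmasked. It sets out from 32: PPTS in MeOH gives diol F5 with the C6 silyl ether intact, MnO2 gives dialdehyde F6, and HF·pyridine frees the C6 hydroxyl, which closes onto the only formyl group it can reach to give lactol aldehyde F7. NaBH4/CeCl3·7H2O at −78 °C reduces the remaining aldehyde to lactol 35, and a lactol-selective oxidation (Ag2CO3 on Celite) gives the lactone. The route is rejoined at 37.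

Step 31. Facial selectivity may be poor if the macrocycle populates a second conformer. The fallback replaces substrate control by reagent control: it sets out from 37 and uses a Shi epoxidation (fructose-derived ketone of the enantiomeric series matched to the required face, KHSO5, buffered), which is general for E-trisubstituted alkenes. It arrives at 38 and makes no new compound (F0).

## Further compounds

F1 | step 21 | (6R,8S,10S)-open-chain β-keto ester with free C3 allylic alcohol | OC/C(C)=C/[C@@H](O[Si](C)(C)C(C)(C)C)C(=C1COC(C)(C)OC1)[C@@H](OCc1ccc(OC)cc1)C[C@H](C)C(=O)CC(=O)OC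
F2 | step 21 | (6R,8S,10S)-open-chain β-keto ester with C3 allylic bromide | BrC/C(C)=C/[C@@H](O[Si](C)(C)C(C)(C)C)C(=C1COC(C)(C)OC1)[C@@H](OCc1ccc(OC)cc1)C[C@H](C)C(=O)CC(=O)OC
F3 | step 15 | C7 alkenylzinc bromide derived from 11 (8S,10S) | Br[Zn]C(=C1COC(C)(C)OC1)[C@@H](OCc1ccc(OC)cc1)C[C@H](C)CO[Si](C)(C)C(C)(C)C
F4 | step 23 | (1R,6R,8S,10S)-C1 alcohol (C1 epimer of 29) | COc1ccc(CO[C@H]2C[C@H](C)[C@H](O)CC/C(C)=C/[C@@H](O[Si](C)(C)C(C)(C)C)C2=C2COC(C)(C)OC2)cc1
F5 | step 29 | (1S,6R,8S,10S)-12,13-diol with C6 TBS ether | C=C(C)C(=O)O[C@H]1C[C@H](C)[C@@H](OC(C)=O)CC/C(C)=C/[C@@H](O[Si](C)(C)C(C)(C)C)C1=C(CO)CO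
F6 | step 29 | (1S,6R,8S,10S)-12,13-dialdehyde with C6 TBS ether | C=C(C)C(=O)O[C@H]1C[C@H](C)[C@@H](OC(C)=O)CC/C(C)=C/[C@@H](O[Si](C)(C)C(C)(C)C)C1=C(C=O)C=O
F7 | step 29 | 6,12-lactol with C13 aldehyde (lactol epimers) | C=C(C)C(=O)O[C@H]1C[C@H](C)[C@@H](OC(C)=O)CC/C(C)=C/[C@H]2OC(O)C(C=O)=C12
F0 | step 31 | none | none
A1 | alternative 1 | trans,trans-trisubstituted γ-lactone carrying the C8 dithiane and the C13 hydroxymethyl group | CC(C)(C)[Si](c1ccccc1)(c1ccccc1)OC[C@H]1OC(=O)[C@@H](CO)[C@@H]1C1(SCCCS1)C[C@H](C)[C@@H](OCc1ccc(OC)cc1)C=C
A2 | alternative 2 | protected macrocyclic core with 4,5-epoxide and butenolide | COc1ccc(CO[C@H]2C[C@H](C)[C@@H](O[Si](C)(C)C(C)(C)C)CC[C@@]3(C)O[C@@H]3[C@H]3OC(=O)C(CO[Si](c4ccccc4)(c4ccccc4)C(C)(C)C)=C23)cc1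
A3 | alternative 3 | ten-membered butenolide with C5 hydroxyl and C4 triethylsilyl ether | C=C(C)C(=O)O[C@H]1C[C@H](C)[C@@H](OC(C)=O)CC[C@@](C)(O[Si](CC)(CC)CC)[C@@H](O)[C@H]2OC(=O)C(CO[Si](c3ccccc3)(c3ccccc3)C(C)(C)C)=C12
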